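The ratio of charged [reagent] to charged [substrate] stood at 3.00 in Saturday's flask. I called this ratio the budget: the reagent available per substrate, which a triple product needs 3 of. Friday's budget was 1.00 and Thursday's 0.500, so in those two flasks the reagent was the limiting reagent.

| setting | beta | epsilon | Saturday's | Friday's | Thursday's |
|---|---|---|---|---|---|
| substrate | 0.20 M | 0.20 M | 0.20 M | 0.20 M | 0.20 M |
| reagent | 0.066 M | 0.51 M | 0.600 M | 0.200 M | 0.100 M |
| remark | run made earlier | run made earlier |  |  |  |
| time |  |  | 12 h | 12 h | 12 h |

| run | time / h | triple product / % | mono adduct / % | substrate / % |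
|---|---|---|---|---|
| beta | 0.417 | 0 | 4.9 | 96.1 |
| beta | 1.33 | 0.2 | 13.9 | 87.2 |
| beta | 2.50 | 1.1 | 16.5 | 82.1 |
| beta | 4.00 | 1.8 | 19.5 | 76.4 |
| beta | 5.00 | 1.2 | 19.9 | 74.9 |
| beta | 6.00 | 2.2 | 19.7 | 76.3 |
| beta | 8.00 | 0.6 | 21.3 | 73.7 |
| epsilon | 0.667 | 6.4 | 30.0 | 53.1 |
| epsilon | 1.00 | 12.9 | 30.8 | 41.8 |
| epsilon | 1.50 | 19.0 | 28.4 | 33.7 |
| epsilon | 2.50 | 26.9 | 26.2 | 23.9 |
| epsilon | 4.00 | 35.6 | 22.7 | 16.3 |
| epsilon | 6.00 | 47.0 | 17.0 | 13.2 |
| epsilon | 8.00 | 54.1 | 19.1 | 12.1 |

(each reading ± 1 percentage point)

* which of these holds the largest part of the substrate at the end of Saturday's (bis adduct / substrate / mono adduct / triple product / tetra adduct)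
* which of these holds the largest part of the substrate at the end of Friday's (bis adduct / substrate / mono adduct / triple product / tetra adduct)
* which of these holds the largest part of the substrate at the end of Thursday's (bis adduct / substrate / mono adduct / triple product / tetra adduct)
* how much triple product is there at the end of Saturday's, in percent of the substrate charged



The readings omit bis adduct, so I counted the gap in each balance as bis adduct and reckoned the uptake, reagent taken per substrate charged. In Thursday's flask every adduct costs at least one reagent, so adducts could hold at most 50.0%, and substrate had to lead. In the epsilon run at 1.00 h the uptake was 0.985, close to Friday's budget, and substrate at 41.8% still stood ahead of mono adduct at 30.8%. I expected substrate to lead in Friday's flask too.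

For Saturday's triple product I took two ways. The epsilon budget was 2.55, and its uptake was 1.80 at 4.00 h and 2.11 at 8.00 h. The unspent part of the budget thus stood at 29.4% at 4.00 h and 17.3% at 8.00 h, so its shrinking had slowed; I assumed that the factor of the last stretch would hold over an equal further stretch, and this assumption leaves 10.3% unspent at 12 h. Keeping epsilon's last share of triple product per uptake gave 69.1%.

The second way let triple product approach its ceiling, a third of the budget, on the same assumption of an unchanged factor, and gave 77.3%. The two parted, and the second cheated: it sent the whole budget into triple product, while epsilon's gap still read 15 percentage points at its last reading. I kept 69.1%.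

The forecast named triple product, substrate and substrate for Saturday's, Friday's and Thursday's, with 66% of triple product, on a profile that “fits sequential addition”.

    substrate + reagent → mono adduct + released group (k = 2.13 L mol⁻¹ h⁻¹)
    reagent + mono adduct → bis adduct + released group (k = 2.95 L mol⁻¹ h⁻¹)
    reagent + bis adduct → triple product + released group (k = 11.6 L mol⁻¹ h⁻¹)
    reagent + triple product ⇌ tetra adduct + released group (K = 3.00, k = 3.33 L mol⁻¹ h⁻¹)
    substrate → decomposition product (k = 1.84 × 10⁻⁴ h⁻¹)

Saturday's flask gave triple product at 70.0%, while Friday's gave substrate at 44.1% and Thursday's substrate at 64.5%. In Saturday's flask the half-life of triple product toward tetra adduct by the forward step alone, 0.47 h at 0.585 h, was short against the 12 h, yet tetra adduct fell from 22.5% at 6.00 h to 14.7% as uptake reached 2.82 of the budget of 3.00. With 0.12 M of substrate and the same reagent, the budget was 5.00, and tetra adduct led at 55.0% over triple product at 44.1%.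

The readings are calculated from invented constants, noise included.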